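The route rests on cutting the O1–C8a bond of chroman 1 (the 3,4-diarylchroman). O1 sits on ring A carbon C8a, ortho to C4a and meta to the C7 oxygen, which is what a Baeyer–Villiger oxidation of a 6-benzyloxyindan-1-one delivers when the aryl carbon migrates. In one operation the peracid inserts oxygen into the C1–C7a bond of indanone 16 and expands it to the six-membered lactone 17, the indanone C3 becoming C4 unchanged. The precursor is a (3S)-3-arylindanone that already carries the central arene and (R)-chroman 2; its stereocentre comes from asymmetric hydroacylation, and ring B is added afterwards by lactone α-arylation.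

Key step: step 12

Remarks on the chemistry
- Boronic acid 14 is taken to be a purchasable building block.
- The senses of induction in steps 6 and 11 are assigned by analogy with simpler substrates of the same reaction classes; if either proves opposite, the mirror-image ligand would be used.
- Stereodescriptors: indanone 16 is 3S and lactone 17 is 4S; both correspond spatially to C4 (S) of the target, whose chroman 1 is trans (3R,4S) and whose chroman 2 is 3R.
- The acetyl carbon of the central arene is carried as a nitrile through steps 3–7, because a nitrile survives enolate arylation, transfer hydrogenation and ionic hydrogenation.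

Step 1
Reactants: 1 2,4-dihydroxy-6-methoxybenzaldehyde
Product: 2 4-(benzyloxy)-2-hydroxy-6-methoxybenzaldehyde
Conditions: BnBr (1.05 equiv), NaHCO3, KI (cat.), MeCN, 80 °C
Reagents that add atoms: benzyl bromide, BrCc1ccccc1
Why: Williamson etherification that should be selective for the 4-hydroxyl, because the 2-hydroxyl is held in a hydrogen bond to the aldehyde and is not deprotonated by the weak base.

Step 2
Reactants: 2 4-(benzyloxy)-2-hydroxy-6-methoxybenzaldehyde
Product: 3 (E)-4-(benzyloxy)-2-hydroxy-6-methoxybenzaldehyde oxime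
Conditions: NH2OH·HCl, NaOAc, EtOH/H2O, 60 °C
Reagents that add atoms: hydroxylamine hydrochloride, NO.Cl
Why: Oxime condensation of a salicylaldehyde-type aldehyde, which prepares the formyl carbon for conversion into the nitrile.

Step 3
Reactants: 3 (E)-4-(benzyloxy)-2-hydroxy-6-methoxybenzaldehyde oxime
Product: 4 5-(benzyloxy)-2-cyano-3-methoxyphenyl trifluoromethanesulfonate
Conditions: Tf2O (2.3 equiv), pyridine, CH2Cl2, −20 °C to rt
Reagents that add atoms: trifluoromethanesulfonic anhydride, O=S(=O)(OS(=O)(=O)C(F)(F)F)C(F)(F)F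
Why: Phenol triflation and aldoxime dehydration in one operation, since the O-sulfonylated E-aldoxime loses triflate under pyridine to give the nitrile, and any benzisoxazole formed by N–O closure would be reopened by the base to the same cyanophenoxide before triflation.

Step 4
Reactants: 5 7-hydroxychroman-4-one
Product: 6 7-(benzyloxy)chroman-4-one
Conditions: BnBr, K2CO3, acetone, reflux
Reagents that add atoms: benzyl bromide, BrCc1ccccc1
Why: Williamson etherification of an acidic phenol para to the ketone under conditions too mild to open the chromanone ring.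

Step 5
Reactants: 6 7-(benzyloxy)chroman-4-one; 4 5-(benzyloxy)-2-cyano-3-methoxyphenyl trifluoromethanesulfonate
Product: 7 rac-4-(benzyloxy)-2-[7-(benzyloxy)-4-oxochroman-3-yl]-6-methoxybenzonitrile
Conditions: Pd2(dba)3 (2.5 mol %), XPhos (6 mol %), K3PO4, toluene, 90 °C
Reagents that add atoms: none
Why: Palladium-catalysed ketone α-arylation in which the electron-poor ortho-cyano triflate adds readily to zerovalent palladium, the phosphate base spares the triflate and the chromanone ring, and the acidic tertiary α-aryl ketone resists a second arylation; C3 is formed racemic and is set in step 6.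

Step 6
Reactants: 7 rac-3-aryl-7-(benzyloxy)chroman-4-one
Product: 8 4-(benzyloxy)-2-[(3R,4R)-7-(benzyloxy)-4-hydroxychroman-3-yl]-6-methoxybenzonitrile (cis)
Conditions: RuCl[(R,R)-TsDPEN](p-cymene) (2 mol %), HCO2H/Et3N (5:2), EtOAc, 40 °C
Reagents that add atoms: none
Why: Noyori–Ikariya asymmetric transfer hydrogenation with dynamic kinetic resolution, in which the α-aryl ketone racemises through its enol in the amine/formic acid medium and the catalyst reduces one enantiomer from the face fixed by the fused arene, so that C4 (R) and, through the cis relationship, C3 (R) are both set by the catalyst.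

Step 7
Reactants: 8 cis-(3R,4R)-3-aryl-7-(benzyloxy)chroman-4-ol
Product: 9 4-(benzyloxy)-2-[(3R)-7-(benzyloxy)chroman-3-yl]-6-methoxybenzonitrile
Conditions: Et3SiH (6 equiv), BF3·OEt2 (2 equiv), CH2Cl2, −78 to −30 °C
Reagents that add atoms: none
Why: Ionic hydrogenation of a benzylic alcohol para to an ether oxygen, in which the C4 cation should be captured by hydride from the excess silane at low temperature before it can lose the C3 proton, so that C3 keeps its R configuration while the nitrile is inert to acid and silane.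

Step 8
Reactants: 9 (R)-isoflavan nitrile
Product: 11 1-{4-(benzyloxy)-2-[(3R)-7-(benzyloxy)chroman-3-yl]-6-methoxyphenyl}ethan-1-one, via NH ketimine 10 (not isolated)
Conditions: MeLi (3 equiv), Et2O/THF, 0 °C to rt; then 2 M HCl, THF, 50 °C
Reagents that add atoms: methyllithium, [Li]C; water, O
Why: Organolithium addition to a nitrile stops at the metallated ketimine, which cannot add a second equivalent, and acid hydrolysis should then release the hindered aryl methyl ketone.

Step 9
Reactants: 11 aryl methyl ketone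
Product: 13 1-{4-(benzyloxy)-2-[(3R)-7-(benzyloxy)chroman-3-yl]-6-methoxyphenyl}ethenyl trifluoromethanesulfonate, via potassium enolate 12 (not isolated)
Conditions: KN(SiMe3)2 (1.1 equiv), THF, −78 °C; PhNTf2, −78 to 0 °C
Reagents that add atoms: N-phenylbis(trifluoromethanesulfonimide), O=S(=O)(N(c1ccccc1)S(=O)(=O)C(F)(F)F)C(F)(F)F
Why: Kinetic enolisation at the only enolisable position and O-sulfonylation give the vinyl triflate, a route that avoids nucleophilic addition to a carbonyl carbon crowded by two ortho substituents.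

Step 10
Reactants: 13 vinyl triflate; 14 (4-(benzyloxy)-2-formylphenyl)boronic acid
Product: 15 5-(benzyloxy)-2-(1-{4-(benzyloxy)-2-[(3R)-7-(benzyloxy)chroman-3-yl]-6-methoxyphenyl}ethenyl)benzaldehyde
Conditions: Pd(OAc)2 (5 mol %), SPhos (10 mol %), K3PO4, toluene/H2O, 60 °C
Reagents that add atoms: none
Why: Suzuki–Miyaura coupling of a vinyl triflate with an arylboronic acid, run with a bulky electron-rich biarylphosphine because both partners are ortho-substituted and because fast coupling limits protodeboronation of the ortho-formyl boronic acid.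

Step 11
Reactants: 15 2-(1-arylethenyl)-5-(benzyloxy)benzaldehyde
Product: 16 (3S)-6-(benzyloxy)-3-{4-(benzyloxy)-2-[(3R)-7-(benzyloxy)chroman-3-yl]-6-methoxyphenyl}-2,3-dihydro-1H-inden-1-one
Conditions: [Rh(nbd)2]BF4 (5 mol %), (R)-BINAP (5.5 mol %), H2 (briefly, to remove norbornadiene), then 15, CH2Cl2, 30 °C
Reagents that add atoms: none
Why: Rhodium-catalysed intramolecular olefin hydroacylation of an α-substituted 2-vinylbenzaldehyde, in which formyl C–H oxidative addition, insertion of the 1,1-diarylethylene into Rh–H with hydride going to the internal carbon, and reductive elimination close the five-membered ketone, the chiral bisphosphine choosing the alkene face so that C3 is formed S.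

Step 12
Reactants: 16 (3S)-3-aryl-6-(benzyloxy)indan-1-one
Product: 17 (4S)-7-(benzyloxy)-4-{4-(benzyloxy)-2-[(3R)-7-(benzyloxy)chroman-3-yl]-6-methoxyphenyl}chroman-2-one
Conditions: mCPBA (2.5 equiv), TsOH·H2O (0.2 equiv), CH2Cl2, 0–4 °C, dark
Reagents that add atoms: 3-chloroperoxybenzoic acid, O=C(OO)c1cccc(Cl)c1
Why: The peracid adds to the C1 carbonyl of 16 and the resulting Criegee adduct rearranges by a 1,2-shift of the aryl carbon C7a from C1 to the proximal peroxide oxygen with loss of 3-chlorobenzoate, which forms the O1–C8a bond of chroman 1. This is the Baeyer–Villiger oxidation of a 1-indanone to a 3,4-dihydrocoumarin, a reaction type known for 3-arylindanones. The six-membered lactone ring arises by ring expansion of the five-membered ketone through this shift and not by cyclisation of an open chain, so no ring-closure geometry has to be met. No stereocentre is formed, and because C3 of 16 is neither the migrating atom nor the migration terminus it becomes C4 of 17 with its S configuration unchanged. The step needs the aryl carbon to migrate in preference to the C2 methylene, which the higher migratory aptitude of an aryl carbon over a primary alkyl carbon should secure, helped by the 6-benzyloxy group being meta to C7a so that it does not conjugate with and deactivate the ketone. It also needs the ketone to react ahead of the alkoxy-substituted arenes, for which the mild peracid, only catalytic acid, low temperature, exclusion of light and a limited excess of oxidant are chosen in place of a more electrophilic peracid.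

Step 13
Reactants: 18 2,6-dimethoxyphenol
Product: 19 2-(benzyloxy)-1,3-dimethoxybenzene
Conditions: BnBr, K2CO3, DMF, rt
Reagents that add atoms: benzyl bromide, BrCc1ccccc1
Why: Williamson etherification, which also turns the phenol from the strongest director into a twisted, weaker one before bromination.

Step 14
Reactants: 19 2-(benzyloxy)-1,3-dimethoxybenzene
Product: 20 3-(benzyloxy)-1-bromo-2,4-dimethoxybenzene
Conditions: NBS, MeCN, 0 °C to rt
Reagents that add atoms: N-bromosuccinimide, O=C1CCC(=O)N1Br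
Why: Electrophilic aromatic bromination of a 1,2,3-trialkoxybenzene goes ortho and para to the two flanking methoxy groups, because the central benzyloxy group is twisted out of conjugation and activates its own para position less.

Step 15
Reactants: 17 (4S)-4-aryl-7-(benzyloxy)chroman-2-one; 20 3-(benzyloxy)-1-bromo-2,4-dimethoxybenzene
Product: 23 (3R,4S)-7-(benzyloxy)-3-[3-(benzyloxy)-2,4-dimethoxyphenyl]-4-{4-(benzyloxy)-2-[(3R)-7-(benzyloxy)chroman-3-yl]-6-methoxyphenyl}chroman-2-one, via chlorozinc lactone enolate 21 (not isolated), via C3-epimeric lactone mixture 22 (not isolated)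
Conditions: LiN(SiMe3)2 (1.1 equiv), THF, −78 °C; ZnCl2, −78 °C to rt; 20, Pd(dba)2 (5 mol %), P(tBu)3 (5 mol %), rt to 50 °C; then DBU (0.5 equiv), rt
Reagents that add atoms: none
Why: Palladium-catalysed α-arylation of an ester enolate used as its zinc enolate, which is mild enough to keep the aryl ester ring closed, after which the new C3 centre is set under thermodynamic control because DBU equilibrates the acidic C3–H until ring B lies trans to the fixed C4 aryl group (3R).

Step 16
Reactants: 23 trans-(3R,4S)-3,4-diarylchroman-2-one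
Product: 24 (2R,3S)-2-[3-(benzyloxy)-2,4-dimethoxyphenyl]-3-{4-(benzyloxy)-2-[(3R)-7-(benzyloxy)chroman-3-yl]-6-methoxyphenyl}-3-[4-(benzyloxy)-2-hydroxyphenyl]propan-1-ol
Conditions: LiAlH4, THF, 0 °C
Reagents that add atoms: none
Why: Hydride reduction of an aryl ester to the phenol and the primary alcohol, fast enough at 0 °C that the transient α-aryl aldehyde is reduced before it can epimerise, so both stereocentres pass through unchanged.

Step 17
Reactants: 24 phenol–primary alcohol
Product: 25 (3R,4S)-7-(benzyloxy)-3-[3-(benzyloxy)-2,4-dimethoxyphenyl]-4-{4-(benzyloxy)-2-[(3R)-7-(benzyloxy)chroman-3-yl]-6-methoxyphenyl}chroman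
Conditions: PPh3, DIAD, THF, 0 °C to rt
Reagents that add atoms: none
Why: Mitsunobu cycloetherification, a 6-exo-tet displacement at the activated primary carbinol carbon by the only free phenol, which touches no stereocentre and re-closes chroman 1 at the ether level while keeping the aryl C–O bond made in step 12 as O1–C8a.

Step 18
Reactants: 25 tetrabenzyl ether of the target
Product: 26 (3R,4S)-3-(3-hydroxy-2,4-dimethoxyphenyl)-4-{4-hydroxy-2-[(3R)-7-hydroxychroman-3-yl]-6-methoxyphenyl}chroman-7-ol (CNP0305801.1)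
Conditions: H2 (1 atm), Pd/C (10 %), EtOAc/MeOH, rt
Reagents that add atoms: none
Why: Hydrogenolysis of the four benzyl aryl ethers under neutral conditions that leave the chroman C–O bonds, the methyl ethers and the three stereocentres untouched.

Compound list
1 | 2,4-dihydroxy-6-methoxybenzaldehyde | COc1cc(O)cc(O)c1C=O | starting material
2 | 4-(benzyloxy)-2-hydroxy-6-methoxybenzaldehyde | COc1cc(OCc2ccccc2)cc(O)c1C=O | intermediate
3 | (E)-4-(benzyloxy)-2-hydroxy-6-methoxybenzaldehyde oxime | COc1cc(OCc2ccccc2)cc(O)c1/C=N/O | intermediate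
4 | 5-(benzyloxy)-2-cyano-3-methoxyphenyl trifluoromethanesulfonate | COc1cc(OCc2ccccc2)cc(OS(=O)(=O)C(F)(F)F)c1C#N | intermediate
5 | 7-hydroxychroman-4-one | O=C1CCOc2cc(O)ccc12 | starting material
6 | 7-(benzyloxy)chroman-4-one | O=C1CCOc2cc(OCc3ccccc3)ccc12 | intermediate
7 | rac-4-(benzyloxy)-2-[7-(benzyloxy)-4-oxochroman-3-yl]-6-methoxybenzonitrile | COc1cc(OCc2ccccc2)cc(C2COc3cc(OCc4ccccc4)ccc3C2=O)c1C#N | intermediate
8 | 4-(benzyloxy)-2-[(3R,4R)-7-(benzyloxy)-4-hydroxychroman-3-yl]-6-methoxybenzonitrile | COc1cc(OCc2ccccc2)cc([C@@H]2COc3cc(OCc4ccccc4)ccc3[C@@H]2O)c1C#N | intermediate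
9 | 4-(benzyloxy)-2-[(3R)-7-(benzyloxy)chroman-3-yl]-6-methoxybenzonitrile | COc1cc(OCc2ccccc2)cc([C@@H]2COc3cc(OCc4ccccc4)ccc3C2)c1C#N | intermediate
10 | 1-{4-(benzyloxy)-2-[(3R)-7-(benzyloxy)chroman-3-yl]-6-methoxyphenyl}ethan-1-imine | COc1cc(OCc2ccccc2)cc([C@@H]2COc3cc(OCc4ccccc4)ccc3C2)c1C(C)=N | intermediate (not isolated)
11 | 1-{4-(benzyloxy)-2-[(3R)-7-(benzyloxy)chroman-3-yl]-6-methoxyphenyl}ethan-1-one | COc1cc(OCc2ccccc2)cc([C@@H]2COc3cc(OCc4ccccc4)ccc3C2)c1C(C)=O | intermediate
12 | potassium 1-{4-(benzyloxy)-2-[(3R)-7-(benzyloxy)chroman-3-yl]-6-methoxyphenyl}ethen-1-olate | COc1cc(OCc2ccccc2)cc([C@@H]2COc3cc(OCc4ccccc4)ccc3C2)c1C(=C)[O-].[K+] | intermediate (not isolated)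
13 | 1-{4-(benzyloxy)-2-[(3R)-7-(benzyloxy)chroman-3-yl]-6-methoxyphenyl}ethenyl trifluoromethanesulfonate | COc1cc(OCc2ccccc2)cc([C@@H]2COc3cc(OCc4ccccc4)ccc3C2)c1C(=C)OS(=O)(=O)C(F)(F)F | intermediate
14 | (4-(benzyloxy)-2-formylphenyl)boronic acid | O=Cc1cc(OCc2ccccc2)ccc1B(O)O | starting material
15 | 5-(benzyloxy)-2-(1-{4-(benzyloxy)-2-[(3R)-7-(benzyloxy)chroman-3-yl]-6-methoxyphenyl}ethenyl)benzaldehyde | COc1cc(OCc2ccccc2)cc([C@@H]2COc3cc(OCc4ccccc4)ccc3C2)c1C(=C)c1ccc(OCc2ccccc2)cc1C=O | intermediate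
16 | (3S)-6-(benzyloxy)-3-{4-(benzyloxy)-2-[(3R)-7-(benzyloxy)chroman-3-yl]-6-methoxyphenyl}-2,3-dihydro-1H-inden-1-one | O=C1C[C@H](c2c(OC)cc(OCc3ccccc3)cc2[C@@H]2COc3cc(OCc4ccccc4)ccc3C2)c2ccc(OCc3ccccc3)cc21 | intermediate (precursor of the key step)
17 | (4S)-7-(benzyloxy)-4-{4-(benzyloxy)-2-[(3R)-7-(benzyloxy)chroman-3-yl]-6-methoxyphenyl}chroman-2-one | O=C1C[C@H](c2c(OC)cc(OCc3ccccc3)cc2[C@@H]2COc3cc(OCc4ccccc4)ccc3C2)c2ccc(OCc3ccccc3)cc2O1 | intermediate (product of the key step)
18 | 2,6-dimethoxyphenol | COc1cccc(OC)c1O | starting material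
19 | 2-(benzyloxy)-1,3-dimethoxybenzene | COc1cccc(OC)c1OCc1ccccc1 | intermediate
20 | 3-(benzyloxy)-1-bromo-2,4-dimethoxybenzene | COc1ccc(Br)c(OC)c1OCc1ccccc1 | intermediate
21 | chlorozinc enolate of lactone 17 (chloro{[(4S)-4-aryl-7-(benzyloxy)-4H-chromen-2-yl]oxy}zinc) | Cl[Zn]OC1=C[C@H](c2c(OC)cc(OCc3ccccc3)cc2[C@@H]2COc3cc(OCc4ccccc4)ccc3C2)c2ccc(OCc3ccccc3)cc2O1 | intermediate (not isolated)
22 | (4S)-7-(benzyloxy)-3-[3-(benzyloxy)-2,4-dimethoxyphenyl]-4-{4-(benzyloxy)-2-[(3R)-7-(benzyloxy)chroman-3-yl]-6-methoxyphenyl}chroman-2-one, mixture of C3 epimers | COc1ccc(C2C(=O)Oc3cc(OCc4ccccc4)ccc3[C@H]2c2c(OC)cc(OCc3ccccc3)cc2[C@@H]2COc3cc(OCc4ccccc4)ccc3C2)c(OC)c1OCc1ccccc1 | intermediate (not isolated)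
23 | (3R,4S)-7-(benzyloxy)-3-[3-(benzyloxy)-2,4-dimethoxyphenyl]-4-{4-(benzyloxy)-2-[(3R)-7-(benzyloxy)chroman-3-yl]-6-methoxyphenyl}chroman-2-one | COc1ccc([C@@H]2C(=O)Oc3cc(OCc4ccccc4)ccc3[C@H]2c2c(OC)cc(OCc3ccccc3)cc2[C@@H]2COc3cc(OCc4ccccc4)ccc3C2)c(OC)c1OCc1ccccc1 | intermediate
24 | (2R,3S)-2-[3-(benzyloxy)-2,4-dimethoxyphenyl]-3-{4-(benzyloxy)-2-[(3R)-7-(benzyloxy)chroman-3-yl]-6-methoxyphenyl}-3-[4-(benzyloxy)-2-hydroxyphenyl]propan-1-ol | COc1ccc([C@H](CO)[C@H](c2c(OC)cc(OCc3ccccc3)cc2[C@@H]2COc3cc(OCc4ccccc4)ccc3C2)c2ccc(OCc3ccccc3)cc2O)c(OC)c1OCc1ccccc1 | intermediate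
25 | (3R,4S)-7-(benzyloxy)-3-[3-(benzyloxy)-2,4-dimethoxyphenyl]-4-{4-(benzyloxy)-2-[(3R)-7-(benzyloxy)chroman-3-yl]-6-methoxyphenyl}chroman | COc1ccc([C@@H]2COc3cc(OCc4ccccc4)ccc3[C@H]2c2c(OC)cc(OCc3ccccc3)cc2[C@@H]2COc3cc(OCc4ccccc4)ccc3C2)c(OC)c1OCc1ccccc1 | intermediate
26 | (3R,4S)-3-(3-hydroxy-2,4-dimethoxyphenyl)-4-{4-hydroxy-2-[(3R)-7-hydroxychroman-3-yl]-6-methoxyphenyl}chroman-7-ol | COc1ccc([C@@H]2COc3cc(O)ccc3[C@H]2c2c(OC)cc(O)cc2[C@@H]2COc3cc(O)ccc3C2)c(OC)c1O | target

Total step count: 18 steps.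
Longest linear sequence: 15 steps (steps 1–3, 5–12 and 15–18, from 1 to 26).

Steps most likely to fail

Step 11 (hydroacylation). The internal alkene carbon carries a doubly ortho-substituted arene, so facial discrimination by the catalyst may be poor and insertion may be slow enough for decarbonylation of the acyl rhodium hydride to compete. Fallback: starting from 15, the ring would be closed without asymmetric induction ([Rh(nbd)2]BF4, dppe, CH2Cl2) to give the C3-epimeric indanone F1. Its trimethylsilyl enol ether F2 (LiN(SiMe3)2, Me3SiCl, THF, −78 °C) would be dehydrogenated with Pd(OAc)2 in MeCN (Saegusa–Ito oxidation) to the 3-arylindenone F3. A copper hydride asymmetric conjugate reduction (Cu(OAc)2, DTBM-SEGPHOS antipode chosen for 3S, polymethylhydrosiloxane, tBuOH, toluene) would then place hydride on C3 and rejoin the route at 16.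

Step 12 (Baeyer–Villiger oxidation). Electrophilic oxidation of the alkoxy-substituted rings by the peracid may outrun oxidation of the ketone, or the methylene carbon may migrate in competition with the aryl carbon. Fallback: starting from 11, Claisen condensation with dimethyl carbonate (NaH, THF, reflux) would give the β-keto ester F4. Pechmann condensation with 3-(benzyloxy)phenol (InCl3, toluene, 80 °C), which closes para to the benzyloxy group, would give the 4-arylcoumarin F5. A copper hydride asymmetric conjugate reduction (Cu(OAc)2, DTBM-SEGPHOS antipode chosen for 4S, (EtO)2MeSiH, tBuOH, toluene) would set C4 and rejoin the route at 17, any lactol from over-reduction being re-oxidised.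

Step 15 (lactone α-arylation). Coupling at the enolate carbon next to the crowded diarylmethine may be slow, and the aryl ester enolate may open by loss of phenoxide to a ketene. Fallback: starting from 17, methanolysis (NaOMe, MeOH, 0 °C) would give the methyl ester phenol F6 and silylation (tBuMe2SiCl, imidazole, DMF) the silyl ether F7. Acyclic ester α-arylation with 20 (LiNCy2, Pd(dba)2, P(tBu)3, toluene, rt) would give the α-aryl ester F8 as a mixture at the new centre. Desilylation and relactonisation (Bu4NF, THF; then TsOH, toluene, 60 °C) would return the epimeric lactone mixture 22, which DBU equilibrates to 23.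

Further compounds
F1 | step 11 | (3RS)-6-(benzyloxy)-3-{4-(benzyloxy)-2-[(3R)-7-(benzyloxy)chroman-3-yl]-6-methoxyphenyl}-2,3-dihydro-1H-inden-1-one | O=C1CC(c2c(OC)cc(OCc3ccccc3)cc2[C@@H]2COc3cc(OCc4ccccc4)ccc3C2)c2ccc(OCc3ccccc3)cc21
F2 | step 11 | {[5-(benzyloxy)-1-{4-(benzyloxy)-2-[(3R)-7-(benzyloxy)chroman-3-yl]-6-methoxyphenyl}-1H-inden-3-yl]oxy}trimethylsilane | C[Si](C)(C)OC1=CC(c2c(OC)cc(OCc3ccccc3)cc2[C@@H]2COc3cc(OCc4ccccc4)ccc3C2)c2ccc(OCc3ccccc3)cc21
F3 | step 11 | 6-(benzyloxy)-3-{4-(benzyloxy)-2-[(3R)-7-(benzyloxy)chroman-3-yl]-6-methoxyphenyl}-1H-inden-1-one | O=C1C=C(c2c(OC)cc(OCc3ccccc3)cc2[C@@H]2COc3cc(OCc4ccccc4)ccc3C2)c2ccc(OCc3ccccc3)cc21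
F4 | step 12 | methyl 3-{4-(benzyloxy)-2-[(3R)-7-(benzyloxy)chroman-3-yl]-6-methoxyphenyl}-3-oxopropanoate | COC(=O)CC(=O)c1c(OC)cc(OCc2ccccc2)cc1[C@@H]1COc2cc(OCc3ccccc3)ccc2C1
F5 | step 12 | 7-(benzyloxy)-4-{4-(benzyloxy)-2-[(3R)-7-(benzyloxy)chroman-3-yl]-6-methoxyphenyl}-2H-chromen-2-one | O=C1C=C(c2c(OC)cc(OCc3ccccc3)cc2[C@@H]2COc3cc(OCc4ccccc4)ccc3C2)c2ccc(OCc3ccccc3)cc2O1
F6 | step 15 | methyl (3S)-3-{4-(benzyloxy)-2-[(3R)-7-(benzyloxy)chroman-3-yl]-6-methoxyphenyl}-3-[4-(benzyloxy)-2-hydroxyphenyl]propanoate | COC(=O)C[C@H](c1c(OC)cc(OCc2ccccc2)cc1[C@@H]1COc2cc(OCc3ccccc3)ccc2C1)c1ccc(OCc2ccccc2)cc1O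
F7 | step 15 | methyl (3S)-3-{4-(benzyloxy)-2-[(3R)-7-(benzyloxy)chroman-3-yl]-6-methoxyphenyl}-3-[4-(benzyloxy)-2-(tert-butyldimethylsilyloxy)phenyl]propanoate | COC(=O)C[C@H](c1c(OC)cc(OCc2ccccc2)cc1[C@@H]1COc2cc(OCc3ccccc3)ccc2C1)c1ccc(OCc2ccccc2)cc1O[Si](C)(C)C(C)(C)C
F8 | step 15 | methyl (3S)-2-[3-(benzyloxy)-2,4-dimethoxyphenyl]-3-{4-(benzyloxy)-2-[(3R)-7-(benzyloxy)chroman-3-yl]-6-methoxyphenyl}-3-[4-(benzyloxy)-2-(tert-butyldimethylsilyloxy)phenyl]propanoate, mixture of C2 epimers | COC(=O)C(c1ccc(OC)c(OCc2ccccc2)c1OC)[C@H](c1c(OC)cc(OCc2ccccc2)cc1[C@@H]1COc2cc(OCc3ccccc3)ccc2C1)c1ccc(OCc2ccccc2)cc1O[Si](C)(C)C(C)(C)C
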